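**Strategy**

The six-membered carbocycle is traced back to a cyclopentane spiro-fused at C1 of a 2,6-dimethoxycyclohexa-2,5-dienone. The fused aromatic ring carries its free C4–OH para to C1 and has two equivalent ortho carbons C2/C6, so it is a masked, symmetric dienone. In the key step acid triggers a dienone–phenol rearrangement: C7′ moves from C1 to C2, the five-membered ring (C1, C7, C8, C8′, C7′) becomes the tetralin ring, the arene is restored, C7′ is set trans to the C8′ methyl and the MOM ether is cleaved. The spirodienone comes from a 1,1-diarylbutyl tosylate by para-alkylation of the phenoxide; C8 and C8′ come from a catalytic desymmetrisation of meso-2,3-dimethylsuccinic anhydride.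

Key step: step 10

Remark (numbering): lignan numbering is used throughout. C1–C6 = fused aromatic ring (OMe on C3/C5, OH on C4), C7 = ring CH2, C8/C8′ = methyl-bearing carbons, C7′ = aryl-bearing carbon, primed ring = pendant 4-hydroxy-3-methoxyphenyl ring.

Assumption: the sense of induction of the Rh/phosphoramidite desymmetrisation (step 3) is set by the ligand antipode; the antipode that arylates the carbonyl next to the (R)-carbon of the meso anhydride is used.

Remark (C7′): the diaryl-bearing carbon is carried as an epimer mixture from step 5 to step 9. This is intended, since the centre is re-made under control of the C8′ methyl in step 10.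

**Route**

Step 1
Reactants: 1 meso-2,3-dimethylsuccinic acid
Product: 2 cis-2,3-dimethylsuccinic anhydride
Conditions: AcCl, reflux; evaporate
Reagents that add atoms: none
Why: Cyclodehydration of the 1,4-diacid to the five-membered anhydride; the acidic, base-free medium should leave both α-centres untouched, so the cis (meso) relationship is kept.

Step 2
Reactants: 3 4-bromo-2,6-dimethoxyphenol
Product: 4 (4-bromo-2,6-dimethoxyphenoxy)(tert-butyl)dimethylsilane
Conditions: TBSCl, imidazole, DMF, rt
Reagents that add atoms: tert-butyldimethylsilyl chloride, CC(C)(C)[Si](C)(C)Cl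
Why: Imidazole-promoted O-silylation of the phenol; no stereocentre is involved.

Step 3
Reactants: 2 cis-2,3-dimethylsuccinic anhydride; 4 (4-bromo-2,6-dimethoxyphenoxy)(tert-butyl)dimethylsilane
Product: 7 (2S,3R)-4-[4-(tert-butyldimethylsilyloxy)-3,5-dimethoxyphenyl]-2,3-dimethyl-4-oxobutanoic acid, via aryllithium 5 (not isolated), via arylzinc triflate 6 (not isolated)
Conditions: 4, n-BuLi, THF, −78 °C; Zn(OTf)2, −78 °C → rt; then 2, [Rh(cod)Cl]2 (4 mol %), TADDOL-derived phosphoramidite L* (8 mol %), THF/DMF, 50 °C; 1 M HCl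
Reagents that add atoms: n-butyllithium, [Li]CCCC (Li, in 5 only); zinc triflate, [Zn+2].[O-]S(=O)(=O)C(F)(F)F.[O-]S(=O)(=O)C(F)(F)F (Zn and triflate, in 6 only)
Why: Rh-catalysed enantioselective desymmetrising acyl cross-coupling of a meso succinic anhydride with an arylzinc made in situ (oxidative addition into one enantiotopic acyl C–O bond, transmetalation, reductive elimination); the ligand selects the carbonyl next to the (R)-carbon and both existing centres are spectators, so the anti (2S,3R) keto acid should result.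

Step 4
Reactants: 8 4-bromo-2-methoxyphenol
Product: 9 4-bromo-2-methoxy-1-(methoxymethoxy)benzene
Conditions: MOMCl, i-Pr2NEt, CH2Cl2, 0 °C → rt
Reagents that add atoms: chloromethyl methyl ether, COCCl
Why: O-Alkylation of the phenol with MOMCl gives an ether that is stable to base and organometallics and labile to acid.

Step 5
Reactants: 7 (2S,3R)-4-[4-(tert-butyldimethylsilyloxy)-3,5-dimethoxyphenyl]-2,3-dimethyl-4-oxobutanoic acid; 9 4-bromo-2-methoxy-1-(methoxymethoxy)benzene
Product: 12 (3S,4R,5RS)-5-[4-(tert-butyldimethylsilyloxy)-3,5-dimethoxyphenyl]-5-[3-methoxy-4-(methoxymethoxy)phenyl]-3,4-dimethyloxolan-2-one, via arylmagnesium bromide 10 (not isolated), via hydroxy acid 11 (not isolated)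
Conditions: 9, Mg, THF, rt; 7, NaH (1.0 equiv), THF, 0 °C; then 10 (1.5 equiv), LaCl3·2LiCl, THF, −20 °C → rt; cold 0.5 M HCl
Reagents that add atoms: magnesium, [Mg] (Mg, in 10 only)
Why: 1,2-Addition of the aryl Grignard reagent to the ketone of the carboxylate salt (LaCl3·2LiCl suppresses enolisation of the α-branched ketone) followed by spontaneous γ-lactonisation; the new quaternary C5 forms as an epimer mixture of no consequence because this centre is re-made in step 10, and C3/C4 are untouched.

Step 6
Reactants: 12 (3S,4R,5RS)-5,5-diaryl-3,4-dimethyloxolan-2-one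
Product: 13 (2S,3S,4RS)-4-[4-(tert-butyldimethylsilyloxy)-3,5-dimethoxyphenyl]-4-[3-methoxy-4-(methoxymethoxy)phenyl]-2,3-dimethylbutanoic acid
Conditions: H2 (5 atm), Pd(OH)2/C, EtOAc/EtOH, 40 °C
Reagents that add atoms: none
Why: Hydrogenolysis of the doubly benzylic (benzhydryl-type) lactone C–O bond on palladium under neutral conditions, where no free C7′ cation arises, so the adjacent C3 centre and the MOM and TBS ethers should survive; the C4 epimer mixture is carried on.

Step 7
Reactants: 13 (2S,3S,4RS)-4,4-diaryl-2,3-dimethylbutanoic acid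
Product: 14 (2S,3S,4RS)-4-[4-(tert-butyldimethylsilyloxy)-3,5-dimethoxyphenyl]-4-[3-methoxy-4-(methoxymethoxy)phenyl]-2,3-dimethylbutan-1-ol
Conditions: BH3·THF, THF, 0 °C → rt; MeOH
Reagents that add atoms: none
Why: Chemoselective borane reduction of the carboxylic acid to the primary alcohol via an acyloxyborane; ethers and stereocentres are inert.

Step 8
Reactants: 14 (2S,3S,4RS)-4,4-diaryl-2,3-dimethylbutan-1-ol
Product: 15 (2S,3S,4RS)-4-[4-(tert-butyldimethylsilyloxy)-3,5-dimethoxyphenyl]-4-[3-methoxy-4-(methoxymethoxy)phenyl]-2,3-dimethylbutyl 4-methylbenzenesulfonate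
Conditions: TsCl, Et3N, DMAP (cat.), CH2Cl2, 0 °C → rt
Reagents that add atoms: p-toluenesulfonyl chloride, Cc1ccc(cc1)S(Cl)(=O)=O
Why: DMAP-catalysed tosylation of the primary alcohol installs the leaving group at C7.

Step 9
Reactants: 15 (2S,3S,4RS)-4,4-diaryl-2,3-dimethylbutyl tosylate
Product: 17 (1RS,2R,3R)-7,9-dimethoxy-1-[3-methoxy-4-(methoxymethoxy)phenyl]-2,3-dimethylspiro[4.5]deca-6,9-dien-8-one, via tetrabutylammonium phenoxide 16 (not isolated)
Conditions: TBAF (1.05 equiv), THF (0.005 M), 0 → 45 °C
Reagents that add atoms: tetrabutylammonium fluoride, CCCC[N+](CCCC)(CCCC)CCCC.[F-] (cation, in 16 only)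
Why: Fluoride desilylation unmasks the 2,6-dimethoxyphenoxide, whose only carbon able to reach C7 is the para carbon C1, so 5-exo-tet para-C-alkylation (Winstein Ar1-5 dearomatising spirocyclisation) should close the cyclopentane; high dilution disfavours intermolecular O-alkylation and the spiro carbon is not stereogenic because the dienone ring is symmetric.

Step 10
Reactants: 17 (1RS,2R,3R)-7,9-dimethoxy-1-[3-methoxy-4-(methoxymethoxy)phenyl]-2,3-dimethylspiro[4.5]deca-6,9-dien-8-one
Product: 20 (−)-(7′R,8R,8′R)-4,4′-dihydroxy-3,3′,5-trimethoxy-2,7′-cyclolignan, via tethered benzylic cation 18 (not isolated), via O-MOM cyclolignan 19 (not isolated)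
Conditions: HCl (1.25 M in MeOH)/CH2Cl2 1:1, anhydrous, 0 → 40 °C
Reagents that add atoms: none
Why: O-Protonation of the cross-conjugated dienone gives a 4-hydroxyarenium ion in which the spiro bond C1–C7′ is doubly activated (arenium electrofuge, p-oxygenated aryl on C7′), so C7′ shifts to the adjacent ring carbon C2, most plausibly by heterolysis to the tethered benzylic cation 18 and re-closure, and loss of H+ re-aromatises to 19, whose MOM ether is methanolysed in the same medium. The closest known reaction type is the dienone–phenol rearrangement of spiro[4.5]deca-6,9-dien-8-ones to 5,6,7,8-tetrahydro-2-naphthols. The one ring closed is the six-membered carbocycle (C1, C2, C7′, C8′, C8, C7), by Ar2-6 attack of C2 on C7′ (6-endo with respect to the C1=C2 arene bond; a suprafacial 1,2-shift in the concerted limit), and it grows out of the five-membered ring C1, C7, C8, C8′, C7′. C7′ is the only stereocentre formed and is controlled by the C8′ methyl: in the chair-like transition state the C7′ aryl and the C8′ methyl are pseudo-equatorial and anti, so both C1 epimers of 17 should converge on 7′R (7′,8′-trans), the all-cis alternative being further penalised by a 1,3-diaxial aryl/C8-methyl contact; C8 and C8′ are spectators. The step needs migration of C7′ rather than C7, secured by the cation-stabilising aryl on C7′ (a primary CH2 cannot compete), while the choice between C2 and C6 is immaterial because the dienone ring is symmetric. Anhydrous methanolic acid keeps the enol-ether methoxy groups intact and intercepts the MOM cation as dimethoxymethane.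

**Compound list**

1 | meso-2,3-dimethylsuccinic acid, (2R,3S)-2,3-dimethylbutanedioic acid | OC(=O)[C@@H](C)[C@@H](C)C(O)=O | starting material
2 | cis-2,3-dimethylsuccinic anhydride, (3R,4S)-3,4-dimethyloxolane-2,5-dione (meso) | O=C1OC(=O)[C@@H](C)[C@H]1C | intermediate
3 | 4-bromo-2,6-dimethoxyphenol | COc1cc(Br)cc(OC)c1O | starting material
4 | (4-bromo-2,6-dimethoxyphenoxy)(tert-butyl)dimethylsilane | COc1cc(Br)cc(OC)c1O[Si](C)(C)C(C)(C)C | intermediate
5 | [4-(tert-butyldimethylsilyloxy)-3,5-dimethoxyphenyl]lithium | [Li]c1cc(OC)c(O[Si](C)(C)C(C)(C)C)c(OC)c1 | intermediate (not isolated)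
6 | [4-(tert-butyldimethylsilyloxy)-3,5-dimethoxyphenyl]zinc triflate | FC(F)(F)S(=O)(=O)O[Zn]c1cc(OC)c(O[Si](C)(C)C(C)(C)C)c(OC)c1 | intermediate (not isolated)
7 | (2S,3R)-4-[4-(tert-butyldimethylsilyloxy)-3,5-dimethoxyphenyl]-2,3-dimethyl-4-oxobutanoic acid | OC(=O)[C@@H](C)[C@@H](C)C(=O)c1cc(OC)c(O[Si](C)(C)C(C)(C)C)c(OC)c1 | intermediate
8 | 4-bromo-2-methoxyphenol | COc1cc(Br)ccc1O | starting material
9 | 4-bromo-2-methoxy-1-(methoxymethoxy)benzene | COCOc1ccc(Br)cc1OC | intermediate
10 | [3-methoxy-4-(methoxymethoxy)phenyl]magnesium bromide | COCOc1ccc([Mg]Br)cc1OC | intermediate (not isolated)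
11 | (2S,3R,4RS)-4-[4-(tert-butyldimethylsilyloxy)-3,5-dimethoxyphenyl]-4-hydroxy-4-[3-methoxy-4-(methoxymethoxy)phenyl]-2,3-dimethylbutanoic acid (C4 epimers) | OC(=O)[C@@H](C)[C@@H](C)C(O)(c1cc(OC)c(O[Si](C)(C)C(C)(C)C)c(OC)c1)c1ccc(OCOC)c(OC)c1 | intermediate (not isolated)
12 | (3S,4R,5RS)-5-[4-(tert-butyldimethylsilyloxy)-3,5-dimethoxyphenyl]-5-[3-methoxy-4-(methoxymethoxy)phenyl]-3,4-dimethyloxolan-2-one (C5 epimers) | O=C1[C@@H](C)[C@@H](C)C(c2cc(OC)c(O[Si](C)(C)C(C)(C)C)c(OC)c2)(c2ccc(OCOC)c(OC)c2)O1 | intermediate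
13 | (2S,3S,4RS)-4-[4-(tert-butyldimethylsilyloxy)-3,5-dimethoxyphenyl]-4-[3-methoxy-4-(methoxymethoxy)phenyl]-2,3-dimethylbutanoic acid (C4 epimers) | OC(=O)[C@@H](C)[C@@H](C)C(c1cc(OC)c(O[Si](C)(C)C(C)(C)C)c(OC)c1)c1ccc(OCOC)c(OC)c1 | intermediate
14 | (2S,3S,4RS)-4-[4-(tert-butyldimethylsilyloxy)-3,5-dimethoxyphenyl]-4-[3-methoxy-4-(methoxymethoxy)phenyl]-2,3-dimethylbutan-1-ol (C4 epimers) | OC[C@@H](C)[C@@H](C)C(c1cc(OC)c(O[Si](C)(C)C(C)(C)C)c(OC)c1)c1ccc(OCOC)c(OC)c1 | intermediate
15 | (2S,3S,4RS)-4-[4-(tert-butyldimethylsilyloxy)-3,5-dimethoxyphenyl]-4-[3-methoxy-4-(methoxymethoxy)phenyl]-2,3-dimethylbutyl 4-methylbenzenesulfonate (C4 epimers) | Cc1ccc(cc1)S(=O)(=O)OC[C@@H](C)[C@@H](C)C(c1cc(OC)c(O[Si](C)(C)C(C)(C)C)c(OC)c1)c1ccc(OCOC)c(OC)c1 | intermediate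
16 | tetrabutylammonium 2,6-dimethoxy-4-[(1RS,2S,3S)-1-[3-methoxy-4-(methoxymethoxy)phenyl]-2,3-dimethyl-4-(tosyloxy)butyl]phenoxide | Cc1ccc(cc1)S(=O)(=O)OC[C@@H](C)[C@@H](C)C(c1cc(OC)c([O-])c(OC)c1)c1ccc(OCOC)c(OC)c1.CCCC[N+](CCCC)(CCCC)CCCC | intermediate (not isolated)
17 | (1RS,2R,3R)-7,9-dimethoxy-1-[3-methoxy-4-(methoxymethoxy)phenyl]-2,3-dimethylspiro[4.5]deca-6,9-dien-8-one (C1 epimers) | O=C1C(OC)=CC2(C=C1OC)C[C@@H](C)[C@@H](C)C2c1ccc(OCOC)c(OC)c1 | intermediate
18 | (2S,3R)-4-(4-hydroxy-3,5-dimethoxyphenyl)-1-[3-methoxy-4-(methoxymethoxy)phenyl]-2,3-dimethylbutan-1-ylium (tethered benzylic cation) | COc1cc(C[C@@H](C)[C@@H](C)[CH+]c2ccc(OCOC)c(OC)c2)cc(OC)c1O | intermediate (not isolated)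
19 | (7′R,8R,8′R)-4-hydroxy-3,3′,5-trimethoxy-4′-(methoxymethoxy)-2,7′-cyclolignan | COc1cc([C@@H]2c3c(cc(OC)c(O)c3OC)C[C@@H](C)[C@H]2C)ccc1OCOC | intermediate (not isolated)
20 | (−)-(7′R,8R,8′R)-4,4′-dihydroxy-3,3′,5-trimethoxy-2,7′-cyclolignan | COc1cc([C@@H]2c3c(cc(OC)c(O)c3OC)C[C@@H](C)[C@H]2C)ccc1O | target

**Step count and risks**

Total step count: 10. Longest linear sequence: 8 (steps 1, 3, 5, 6, 7, 8, 9, 10; the sequence from 3 through step 2 is equally long).

Steps most likely to fail:

1. Step 10 (key step). The C7′ cation manifold may be diverted before or after ring closure: loss of the C8′ proton (E1, eroding C8′), intermolecular arylation, or alkylation of the electron-rich phenolic product by MOM-derived electrophiles. If part of the shift runs concerted, the C1 epimer ratio of 17 would be copied into C7′ instead of converging; a 7′,8′-cis by-product would be expected to drain into the trans isomer under the same acid by reversible ipso-protonation at C2. Fallback (acylative dienone–phenol rearrangement, trap and release): setting out from 17, Ac2O with catalytic H2SO4 at 0 °C → rt should give the diacetate of the target F1. The new phenol is acetylated as it forms, which deactivates the product ring and takes it out of the acid equilibrium, and the MOM ether is acetolysed to the aryl acetate. K2CO3 in MeOH at rt then returns to the route at 20.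

2. Step 3. Transmetalation and acyl transfer may be slow with the bulky silyloxy-dimethoxyaryl zinc, the enantioselectivity may be insufficient, or the centre α to the new ketone may partly epimerise. Fallback (organocatalytic desymmetrisation, then acylation): setting out from 2, cinchona-alkaloid-mediated methanolysis (quinine or quinidine, MeOH, toluene, −50 °C; the pseudo-enantiomer that opens the carbonyl next to the (S)-carbon) should give the hemiester F2. (COCl)2 with catalytic DMF gives the acid chloride F3, and Pd(PPh3)4-catalysed Negishi acylation with arylzinc 6 gives the keto ester F4. Neutral ester cleavage (Me3SnOH, 1,2-dichloroethane, 70 °C) returns to the route at 7.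

3. Step 6. Hydrogenolysis of the hindered tertiary C–O bond may be sluggish; forcing it with acid would ionise C7′ (alkene formation erodes C8′) and cleave the MOM ether. Fallback (reduce first, then deoxygenate the carbinol on nickel): setting out from 12, LiBH4 in THF should give the diol F5. Neutral-washed W-2 Raney nickel in refluxing EtOH then hydrogenolyses the diaryl carbinol and returns to the route at 14, bypassing 13.

Further compounds
F1 | step 10 | (7′R,8R,8′R)-4,4′-diacetoxy-3,3′,5-trimethoxy-2,7′-cyclolignan | COc1cc([C@@H]2c3c(cc(OC)c(OC(C)=O)c3OC)C[C@@H](C)[C@H]2C)ccc1OC(C)=O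
F2 | step 3 | (2R,3S)-4-methoxy-2,3-dimethyl-4-oxobutanoic acid | COC(=O)[C@@H](C)[C@@H](C)C(O)=O
F3 | step 3 | methyl (2S,3R)-4-chloro-2,3-dimethyl-4-oxobutanoate | COC(=O)[C@@H](C)[C@@H](C)C(Cl)=O
F4 | step 3 | methyl (2S,3R)-4-[4-(tert-butyldimethylsilyloxy)-3,5-dimethoxyphenyl]-2,3-dimethyl-4-oxobutanoate | COC(=O)[C@@H](C)[C@@H](C)C(=O)c1cc(OC)c(O[Si](C)(C)C(C)(C)C)c(OC)c1
F5 | step 6 | (1RS,2R,3S)-1-[4-(tert-butyldimethylsilyloxy)-3,5-dimethoxyphenyl]-1-[3-methoxy-4-(methoxymethoxy)phenyl]-2,3-dimethylbutane-1,4-diol | OC[C@@H](C)[C@@H](C)C(O)(c1cc(OC)c(O[Si](C)(C)C(C)(C)C)c(OC)c1)c1ccc(OCOC)c(OC)c1
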